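The constants of this flask are hidden, so we read one number from the runs and fold the charge and the time into it.

| flask | substrate | reagent | remark | time |
|---|---|---|---|---|
| south | 15 mM | 2 equiv | the very flask that is asked about, followed so far |  |
| north | 10 mM | 2 equiv | run made earlier |  |
| flask | 15 mM | 2.00 equiv |  | 2.0 d |

| run | time / h | substrate / % | single product / % |
|---|---|---|---|
| south | 3.00 | 66.5 | 28.1 |
| south | 6.00 | 51.3 | 34.4 |
| south | 8.00 | 46.0 | 33.1 |
| south | 12.0 | 41.5 | 27.9 |
| south | 15.0 | 40.4 | 24.6 |
| south | 20.0 | 37.7 | 19.8 |
| north | 3.00 | 73.6 | 22.3 |
| north | 6.00 | 59.3 | 30.6 |
| north | 8.00 | 52.4 | 34.0 |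
| north | 12.0 | 46.4 | 32.4 |
| north | 15.0 | 44.1 | 31.4 |
| north | 20.0 | 41.2 | 27.3 |

(each reading ± 0.5 percentage points)

1. how much substrate there is at 2.0 d, in percent of the substrate charged
2. how much single product there is at 2.0 d, in percent of the substrate charged
3. how much other mono adduct there is at 2.0 d, in percent of the substrate charged
4. how much bis adduct there is at 2.0 d, in percent of the substrate charged



1. We work with the fraction of substrate left. In the south run, the first reading gives ln(1/fraction left) = 0.408 at 15 mM and 3.00 h.

2. We scale that value by c(substrate)·t and call the result the clock, a Damköhler number. For the south flask at the asked time, the clock stands at 6.53. It counts how long substrate and reagent have had to meet. If every step is bimolecular, flasks with equal equivalents and equal clock hold equal fractions.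

3. The last south reading stands at 2.72. Between 12.0 h and 20.0 h, the logarithms of the substrate and single product fractions fell. We carry both slopes along the clock to the asked time. Our estimate is 26.9% substrate, 5.96% single product and 67.1% for other mono adduct and bis adduct together, which the readings do not separate.

4. Now the test. South at 8.00 h and north at 12.0 h share a clock of 1.09. Their substrate differs by 0.4 percentage points and their single product by 0.7 points, against 0.71 points for the scatter of a difference. At this one shared clock, one number was enough for these two species.

The forecast says 30% substrate, 10% single product, 10% other mono adduct and 50% bis adduct, noting “the split is poorly determined”, and it stands above our estimates of substrate and single product.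

The flask gives 28.7% substrate, 8.76% single product, 6.86% other mono adduct and 55.7% bis adduct, so our reckoning was 1.8 points low for substrate and 2.8 points low for single product.

    substrate + reagent ⇌ single product + released group (K = 0.590, k = 0.00149 L mol⁻¹ s⁻¹)
    substrate + reagent → other mono adduct + released group (k = 6.41 × 10⁻⁵ L mol⁻¹ s⁻¹)
    reagent + single product → bis adduct + released group (k = 0.00103 L mol⁻¹ s⁻¹)
    reagent + other mono adduct → bis adduct + released group (k = 5.12 × 10⁻⁵ L mol⁻¹ s⁻¹)

In the flask at the asked time, single product is made at 0.475 of the rate at which it is used up, each step taken net. A neighbour with the same equivalents, charged with 6.0 mM and read at 2.0 d, has a clock of 2.61, just short of the 2.72 of the south reading. That reading held 37.7% substrate and 19.8% single product; the neighbour holds 37.9% and 20.7%.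

The earlier runs and the new flask were computed for an exercise, noise included.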